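The red flask is asked about at 39 h, far beyond the last reading at 6.5 h, so the question there is how long target survives once it is made.

| setting | grey | blue | teal | ochre | red |
|---|---|---|---|---|---|
| starting material | 1.00 M | 0.600 M | 3.00 M | 1.00 M | 1.00 M |
| reagent | 3.00 M | 2.60 M | 3.00 M | 3.00 M | 3.00 M |
| catalyst | 0.0300 M | 0.0300 M | 0.0300 M | 0.0300 M | 0.0300 M |
| target |  |  |  | 0.300 M |  |
| time |  |  |  |  | 39 h |

| run | time / h | [target] / M |
|---|---|---|
| grey run | 0.81 | 0.092 |
| grey run | 1.6 | 0.142 |
| grey run | 2.4 | 0.224 |
| grey run | 3.2 | 0.271 |
| grey run | 4.1 | 0.324 |
| grey run | 4.9 | 0.341 |
| grey run | 5.7 | 0.385 |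
| grey run | 6.5 | 0.434 |
| blue run | 0.81 | 0.038 |
| blue run | 1.6 | 0.087 |
| blue run | 2.4 | 0.115 |
| blue run | 3.2 | 0.152 |
| blue run | 4.1 | 0.169 |
| blue run | 4.9 | 0.188 |
| blue run | 5.7 | 0.240 |
| blue run | 6.5 | 0.235 |
| teal run | 0.81 | 0.229 |
| teal run | 1.6 | 0.406 |
| teal run | 2.4 | 0.546 |
| teal run | 3.2 | 0.689 |
| teal run | 4.1 | 0.822 |
| teal run | 4.9 | 0.899 |
| teal run | 5.7 | 1.003 |
| teal run | 6.5 | 1.070 |
| ochre run | 0.81 | 0.372 |
| ochre run | 1.6 | 0.431 |
| ochre run | 2.4 | 0.477 |
| ochre run | 3.2 | 0.515 |
| ochre run | 4.1 | 0.560 |
| ochre run | 4.9 | 0.580 |
| ochre run | 5.7 | 0.605 |
| ochre run | 6.5 | 0.600 |

(scatter of a reading: 0.01 M)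

1. reaction order in [starting material] at the outset, round the charge of the grey run, defined at two percent of the starting material turned into target (one fixed amount of target, the same in the runs compared)
2. reaction order in [reagent] at the outset, round the charge of the grey run, defined at two percent of the starting material turned into target
3. target in the red run at 39 h, as a share of the starting material charged
4. which of these the readings show (the second partner kills the catalyst / nothing beyond the main steps / the product reacts on with the second partner / the second partner is lost by itself / the second partner ties up the catalyst)

- Overall: starting material + reagent -> target, with catalyst as catalyst.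
- Constant volume, constant temperature.
- What is held in complexes is read along with the free species.
- "The second partner" is reagent.
- An order is taken over about fifteen percent of the charge, up and down.

The grey and ochre flasks differ by the 0.300 M of target put into ochre at the start. Over the last two readings, the gap between them averages 0.193 M around 6.10 h, less than was put in. Read as a steady fractional loss, this gap gives 13.8 h: the target lifetime, the time over which a stock of target shrinks by the factor e while c_reagent stays near 3.00 M. It is a pseudo-first-order lifetime, and it is a reading that carries the scatter.

That lifetime is my own reading, and my colleague and I hold different simple views of the red flask. My view is the simpler one: as an assumption, I hold c_reagent in the red flask at its charge of 3.00 M, and so keep the lifetime unchanged out to 39 h. The first grey reading gives a making constant of 0.114 h⁻¹. Starting material then feeds target at that fractional rate while target drains at one per lifetime, a loss constant of 0.0723 h⁻¹. The 39 h of the red flask is 2.82 lifetimes, and my reckoning leaves 13.1 % of the charge as target.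

My colleague made the forecast and argues from the ochre flask that “target itself matters, not elapsed time”. The forecast puts c_reagent into the rate as a factor and lets it fall during the integration, which gives a different number from mine. It reads 0.97 for the order in starting material, 1 for the order in reagent, 37 % for the red flask, and the verdict: the product reacts on with the second partner.

The simulation gives 0.97 and 0.74 for the orders, 31.3 % for the red flask, and the verdict: the product reacts on with the second partner.

    catalyst + starting material ⇌ catalyst-substrate complex (14.51 M⁻¹ h⁻¹, 156.2 h⁻¹)
    catalyst-substrate complex + reagent → target + catalyst (20.66 M⁻¹ h⁻¹)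
    target + reagent → side product (0.02268 M⁻¹ h⁻¹)

The red share lies nearer the forecast than my 13.1 %, though the order in reagent parts from the forecast's 1. Where the two flasks have made the same amount, the ochre rate is 0.81 of the grey rate. My fixed lifetime keeps its place in the grey readings, which span 0.471 of a lifetime, with target at 14.5 % of the reagent charge. Scaled inversely with c_reagent, it also serves the teal flask. Teal reaches 1.50 M of target at 33.4 h, where c_reagent stands at or below 1.50 M, so its target lifetime there is at least about 27.7 h.

The readings stem from a simulated flask on assumed constants, and the scatter is random.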